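The runs are simulated for substances that don't exist, and the scatter is random.

Late in the summer run, at 3.00 h, the target stands at 12.6% of the charge and the electrophile at 86.9%, so that flask is still far from its end.

| flask | electrophile | free base | gas | remark | time |
|---|---|---|---|---|---|
| summer | 27 mM | 54 mM | 4 mM (held) | run made earlier |  |
| red | 18 mM | 54.0 mM | 4.0 mM (held) |  | 5.0 h |
| amber | 18 mM | 81.0 mM | 4.0 mM (held) |  | 5.0 h |
| blue | 18 mM | 120 mM | 4.0 mM (held) |  | 5.0 h |

- summer (time / h: electrophile / %, target / %): 0.250: 98.3, 0; 0.500: 96.8, 1.6; 1.33: 95.3, 6.1; 3.00: 86.9, 12.6

(readings scatter by 1 percentage point)

- at the start none of nucleophile is dissolved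
- steps that have been proposed: electrophile + nucleophile -> acid set free + target; nucleophile + acid set free <-> protonated nucleophile; acid set free + free base <-> salt of the base; free base <-> dormant form; gas <-> nucleophile
- no earlier run changes the charge of free base; that part of a forecast is a guess

1. part of the electrophile that has reacted at the end, red
2. part of the electrophile that has reacted at the end, amber
3. part of the electrophile that has reacted at the end, blue
4. what raising the concentration of free base from its lowest to its highest value here does to the part of the electrophile that has reacted (changes below 5 percentage points count as none) (no change / it rises / it falls)

The readings give a ladder of times. On the shortest rung, the nucleophile starts undissolved and the target reads 0% at 0.250 h and 1.6% at 0.500 h, a lag shorter than the run. The next rung is the steady turnover: at the pace of the last reading, the summer charge lasts 23.8 h.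

With 12.6% of the charge turned to target at the last reading, the summer readings do not tell a steady amount per hour from a steady fraction per hour. The lag points to the gas crossing, so this reckoning takes that crossing as the rate-limiting step. The gas is held as before, so on this reckoning the amount per hour stays the same, and a charge 0.667 of the summer one is used sooner. That gives 15.9 h: the clearing time, the time in which the steady turnover uses up a charge.

The last rung is this clearing time. Because the lag in the summer readings ends well before it, and the asked 5.0 h also falls short of it, this reckoning puts the reacted fraction at the time over the clearing time, 31.5% in red. No earlier run changes the free base, so giving amber and blue the same figure is a guess.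

The forecast gives 21.5% for red, 21.5% for amber and 21.5% for blue, with the trend no change: “More base should therefore change little”. It stands below this reckoning and agrees with it on the trend.

The flask gives 30.4% for red, 30.4% for amber and 30.4% for blue, and the trend is no change, a change of 0.0083 percentage points.

    electrophile + nucleophile → acid set free + target (k = 2.40 M⁻¹ min⁻¹)
    nucleophile + acid set free ⇌ protonated nucleophile, settled at all times (K = 2.50 × 10⁶ M⁻¹)
    acid set free + free base ⇌ salt of the base, settled at all times (K = 22.0 M⁻¹)
    free base ⇌ dormant form (K = 0.620, k = 0.00190 min⁻¹)
    gas ⇌ nucleophile, rate k5*(csat - [nucleophile]) (kL = 0.0110 min⁻¹)

At 2.50 h in amber, the step to target has 49% of its turnover up to 5.0 h behind it, and the gas crossing reaches the midpoint of its own turnover at 2.46 h, so both run evenly. The step from free base to dormant form in amber has more behind it than the step to target, 68%, and passes its midpoint at 1.64 h. The clearing time gives 31.5% for red against the 30.4% found. For amber read at 2.0 h, it gives 12.6%, and that flask stands at 11.7%.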